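**Retrosynthetic overview**

- The strategy rests on the α-ketol of ring C: the tertiary carbinol C3 (carrying OH and ring B) is bonded directly to the C4 ketone carbon, which sits on ring A at C4a. The C3–C4 bond is cut as an acyl anion at C4 (from a ring A aldehyde) adding to a ring B ketone at C3, the two tethered through O1–C2.
- The keto-aldehyde 15 comes from O-alkylation of 2,6-dihydroxy-4-methoxybenzaldehyde 13 with the ring B chloromethyl ketone 11, followed by silylation of the remaining phenol.
- Ketone 11 comes from aryl bromide 7 by bromine–lithium exchange and acylation with 2-chloro-N-methoxy-N-methylacetamide. Bromine is bought in place (4-bromo-3-methoxyphenol), because brominating an ortho-prenylphenol would risk bromoetherification and the wrong ring position. The prenyl group is set between the two oxygens by carbamate-directed ortho-lithiation.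
- Rings A and B are bought as arenes. Ring C is the only ring made (step 9), and the two silyl ethers come off last.

Key step: step 9

Assumption: the (5aS,10bR) antipode of the aminoindanol-derived triazolium salt is taken as the hand that delivers the (3S) carbinol; should a trial cyclisation show the opposite sense, the (5aR,10bS) salt is used with no other change.

**Route**

Step 1
Reactants: 1 4-bromo-3-methoxyphenol
Product: 2 4-bromo-3-methoxyphenyl N,N-diethylcarbamate
Conditions: Et2NCOCl, K2CO3, MeCN, reflux
Reagents that add atoms: N,N-diethylcarbamoyl chloride, CCN(CC)C(Cl)=O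
Why: O-carbamoylation of the phenoxide (acyl substitution at the carbamoyl chloride) installs a strong oxygen-based directing group for the ortho-metalation that follows and leaves the aryl bromide untouched.

Step 2
Reactants: 2 4-bromo-3-methoxyphenyl N,N-diethylcarbamate; 3 1-bromo-3-methylbut-2-ene (prenyl bromide)
Product: 5 4-bromo-3-methoxy-2-(3-methylbut-2-en-1-yl)phenyl N,N-diethylcarbamate, via aryllithium 4 (not isolated)
Conditions: LiN(iPr)2, THF, −78 °C; then CuBr·SMe2 (10 mol %), 3, −78 → −30 °C
Reagents that add atoms: none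
Why: Directed ortho-metalation: the amide base does not exchange with the aryl bromide and should remove the proton flanked by the carbamate and methoxy oxygens, and the aryllithium is allylated at the primary carbon of the bromide in the cold before an anionic Fries shift of the carbamoyl group can set in.

Step 3
Reactants: 5 4-bromo-3-methoxy-2-(3-methylbut-2-en-1-yl)phenyl N,N-diethylcarbamate
Product: 6 4-bromo-3-methoxy-2-(3-methylbut-2-en-1-yl)phenol
Conditions: NaOH, EtOH/H2O, reflux; then aq. NH4Cl
Reagents that add atoms: none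
Why: Basic carbamate hydrolysis (addition–elimination at the carbamoyl carbon, then decarboxylation) frees the phenol under conditions to which the prenyl alkene, the aryl bromide and the methyl ether are inert, and the near-neutral work-up avoids acid-induced chroman formation.

Step 4
Reactants: 6 4-bromo-3-methoxy-2-(3-methylbut-2-en-1-yl)phenol
Product: 7 [4-bromo-3-methoxy-2-(3-methylbut-2-en-1-yl)phenoxy]tri(propan-2-yl)silane
Conditions: TIPSCl, imidazole, DMF, 40 °C
Reagents that add atoms: chlorotri(propan-2-yl)silane (TIPSCl), CC(C)[Si](Cl)(C(C)C)C(C)C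
Why: Imidazole-promoted O-silylation gives a bulky aryl silyl ether that withstands butyllithium, carbonate and amine bases and is removed later by fluoride.

Step 5
Reactants: 7 [4-bromo-3-methoxy-2-(3-methylbut-2-en-1-yl)phenoxy]tri(propan-2-yl)silane; 8 2-chloro-N-methoxy-N-methylacetamide
Product: 11 2-chloro-1-{2-methoxy-3-(3-methylbut-2-en-1-yl)-4-[tri(propan-2-yl)silyloxy]phenyl}ethan-1-one, via aryllithium 9 (not isolated), via lithium hemiaminal alkoxide 10 (not isolated)
Conditions: n-BuLi, THF, −78 °C; then 8, −78 → −20 °C; cold 1 M HCl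
Reagents that add atoms: none
Why: Bromine–lithium exchange followed by Weinreb ketone synthesis: the chelated tetrahedral adduct of the aryllithium with the N-methoxy-N-methylamide persists until the quench, so the chloromethyl ketone should form without over-addition or loss of chloride.

Step 6
Reactants: 12 2-hydroxy-4,6-dimethoxybenzaldehyde
Product: 13 2,6-dihydroxy-4-methoxybenzaldehyde
Conditions: AlCl3 (3 equiv), CH2Cl2, 0 °C → reflux; aq. HCl
Reagents that add atoms: none
Why: Chelation-directed Lewis acid ether cleavage: aluminium held between the formyl oxygen and the ortho methoxy oxygen activates only that methyl group for attack by chloride, so the para methoxy group should stay.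

Step 7
Reactants: 13 2,6-dihydroxy-4-methoxybenzaldehyde; 11 2-chloro-1-{2-methoxy-3-(3-methylbut-2-en-1-yl)-4-[tri(propan-2-yl)silyloxy]phenyl}ethan-1-one
Product: 14 2-hydroxy-4-methoxy-6-(2-{2-methoxy-3-(3-methylbut-2-en-1-yl)-4-[tri(propan-2-yl)silyloxy]phenyl}-2-oxoethoxy)benzaldehyde
Conditions: K2CO3 (1.1 equiv), NaI (10 mol %), acetone, rt; 13 in slight excess (1.3 equiv)
Reagents that add atoms: none
Why: Williamson ether synthesis with in situ Finkelstein halide exchange: the two hydroxyls of 13 are equivalent so one constitution results, and the remaining ortho phenoxide is a poor nucleophile that also deactivates the aldehyde towards Rap–Stoermer aldol condensation.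

Step 8
Reactants: 14 2-hydroxy-4-methoxy-6-(2-{2-methoxy-3-(3-methylbut-2-en-1-yl)-4-[tri(propan-2-yl)silyloxy]phenyl}-2-oxoethoxy)benzaldehyde
Product: 15 2-[tert-butyl(dimethyl)silyloxy]-4-methoxy-6-(2-{2-methoxy-3-(3-methylbut-2-en-1-yl)-4-[tri(propan-2-yl)silyloxy]phenyl}-2-oxoethoxy)benzaldehyde
Conditions: TBSCl, imidazole, DMF, 0 °C → rt
Reagents that add atoms: tert-butyl(chloro)dimethylsilane (TBSCl), CC(C)(C)[Si](C)(C)Cl
Why: O-silylation of the chelated phenol removes the acidic proton that would otherwise quench carbene and amine in the next step, with a group small enough not to bury the aldehyde; imidazole is too weak a base to enolise the ketone.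

Step 9
Reactants: 15 2-[tert-butyl(dimethyl)silyloxy]-4-methoxy-6-(2-{2-methoxy-3-(3-methylbut-2-en-1-yl)-4-[tri(propan-2-yl)silyloxy]phenyl}-2-oxoethoxy)benzaldehyde
Product: 16 (3S)-5-[tert-butyl(dimethyl)silyloxy]-3-hydroxy-7-methoxy-3-{2-methoxy-3-(3-methylbut-2-en-1-yl)-4-[tri(propan-2-yl)silyloxy]phenyl}-2,3-dihydro-4H-chromen-4-one
Conditions: (5aS,10bR)-2-(pentafluorophenyl)-5a,10b-dihydro-4H,6H-indeno[2,1-b][1,2,4]triazolo[4,3-d][1,4]oxazin-2-ium tetrafluoroborate (10 mol %), Et3N (10 mol %), degassed toluene (0.05 M), rt, Ar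
Reagents that add atoms: none
Why: Et3N frees the triazolylidene carbene, which adds to the ring A aldehyde; proton transfer gives the hydroxy-enamine, an acyl anion equivalent at the future C4, which attacks the tethered ring B ketone carbon (future C3), and collapse of the adduct releases the carbene and leaves the C4 ketone. The closest known reaction is the enantioselective carbene-catalysed intramolecular crossed aldehyde–ketone benzoin cyclisation of 2-(2-aryl-2-oxoethoxy)benzaldehydes to 3-aryl-3-hydroxychroman-4-ones, of which this is a direct case. Ring C closes by 6-exo-trig attack, forming the C3–C4 bond. The C3 configuration is set by the catalyst: the fused aminoindanol backbone blocks one face of the hydroxy-enamine and its OH hydrogen-bonds to the ketone oxygen, so the ketone is held in one orientation and offers one enantioface. The selectivity needed is cross- over homo-coupling and benzoin over aldol: only the aldehyde can become the donor and only the ketone is left as acceptor, dilution suppresses intermolecular coupling, and catalytic weak amine in toluene should leave the aryloxymethyl ketone un-enolised. The product carbinol is quaternary and cannot epimerise, and conjugation of the new ketone with ring A should make the closure effectively irreversible.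

Step 10
Reactants: 16 (3S)-5-[tert-butyl(dimethyl)silyloxy]-3-hydroxy-7-methoxy-3-{2-methoxy-3-(3-methylbut-2-en-1-yl)-4-[tri(propan-2-yl)silyloxy]phenyl}-2,3-dihydro-4H-chromen-4-one
Product: 17 (3S)-3,5-dihydroxy-3-[4-hydroxy-2-methoxy-3-(3-methylbut-2-en-1-yl)phenyl]-7-methoxy-2,3-dihydro-4H-chromen-4-one (EANPDB:LEGU_00502)
Conditions: Bu4NF (2.5 equiv), AcOH (2.5 equiv), THF, 0 °C
Reagents that add atoms: none
Why: Fluoride-induced cleavage of both aryl silyl ethers through pentacoordinate silicon; the acetic acid buffer keeps the medium from turning basic, so the α-ketol should neither ring-open nor dehydrate, and the quaternary C3 cannot epimerise.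

**Compound list**

1 | 4-bromo-3-methoxyphenol | COc1cc(O)ccc1Br | starting material
2 | 4-bromo-3-methoxyphenyl N,N-diethylcarbamate | CCN(CC)C(=O)Oc1ccc(Br)c(OC)c1 | intermediate
3 | 1-bromo-3-methylbut-2-ene (prenyl bromide) | CC(C)=CCBr | starting material
4 | [3-bromo-6-(diethylcarbamoyloxy)-2-methoxyphenyl]lithium | CCN(CC)C(=O)Oc1ccc(Br)c(OC)c1[Li] | intermediate
5 | 4-bromo-3-methoxy-2-(3-methylbut-2-en-1-yl)phenyl N,N-diethylcarbamate | CCN(CC)C(=O)Oc1ccc(Br)c(OC)c1CC=C(C)C | intermediate
6 | 4-bromo-3-methoxy-2-(3-methylbut-2-en-1-yl)phenol | COc1c(Br)ccc(O)c1CC=C(C)C | intermediate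
7 | [4-bromo-3-methoxy-2-(3-methylbut-2-en-1-yl)phenoxy]tri(propan-2-yl)silane | COc1c(Br)ccc(O[Si](C(C)C)(C(C)C)C(C)C)c1CC=C(C)C | intermediate
8 | 2-chloro-N-methoxy-N-methylacetamide | CON(C)C(=O)CCl | starting material
9 | {2-methoxy-3-(3-methylbut-2-en-1-yl)-4-[tri(propan-2-yl)silyloxy]phenyl}lithium | [Li]c1ccc(O[Si](C(C)C)(C(C)C)C(C)C)c(CC=C(C)C)c1OC | intermediate
10 | lithium 2-chloro-1-[methoxy(methyl)amino]-1-{2-methoxy-3-(3-methylbut-2-en-1-yl)-4-[tri(propan-2-yl)silyloxy]phenyl}ethan-1-olate | [Li]OC(CCl)(N(C)OC)c1ccc(O[Si](C(C)C)(C(C)C)C(C)C)c(CC=C(C)C)c1OC | intermediate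
11 | 2-chloro-1-{2-methoxy-3-(3-methylbut-2-en-1-yl)-4-[tri(propan-2-yl)silyloxy]phenyl}ethan-1-one | O=C(CCl)c1ccc(O[Si](C(C)C)(C(C)C)C(C)C)c(CC=C(C)C)c1OC | intermediate
12 | 2-hydroxy-4,6-dimethoxybenzaldehyde | COc1cc(O)c(C=O)c(OC)c1 | starting material
13 | 2,6-dihydroxy-4-methoxybenzaldehyde | COc1cc(O)c(C=O)c(O)c1 | intermediate
14 | 2-hydroxy-4-methoxy-6-(2-{2-methoxy-3-(3-methylbut-2-en-1-yl)-4-[tri(propan-2-yl)silyloxy]phenyl}-2-oxoethoxy)benzaldehyde | O=Cc1c(O)cc(OC)cc1OCC(=O)c1ccc(O[Si](C(C)C)(C(C)C)C(C)C)c(CC=C(C)C)c1OC | intermediate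
15 | 2-[tert-butyl(dimethyl)silyloxy]-4-methoxy-6-(2-{2-methoxy-3-(3-methylbut-2-en-1-yl)-4-[tri(propan-2-yl)silyloxy]phenyl}-2-oxoethoxy)benzaldehyde | O=Cc1c(O[Si](C)(C)C(C)(C)C)cc(OC)cc1OCC(=O)c1ccc(O[Si](C(C)C)(C(C)C)C(C)C)c(CC=C(C)C)c1OC | intermediate
16 | (3S)-5-[tert-butyl(dimethyl)silyloxy]-3-hydroxy-7-methoxy-3-{2-methoxy-3-(3-methylbut-2-en-1-yl)-4-[tri(propan-2-yl)silyloxy]phenyl}-2,3-dihydro-4H-chromen-4-one | COc1cc(O[Si](C)(C)C(C)(C)C)c2c(c1)OC[C@@](O)(c1ccc(O[Si](C(C)C)(C(C)C)C(C)C)c(CC=C(C)C)c1OC)C2=O | intermediate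
17 | (3S)-3,5-dihydroxy-3-[4-hydroxy-2-methoxy-3-(3-methylbut-2-en-1-yl)phenyl]-7-methoxy-2,3-dihydro-4H-chromen-4-one | COc1cc(O)c2c(c1)OC[C@@](O)(c1ccc(O)c(CC=C(C)C)c1OC)C2=O | target

**Step count**

Total: 10 steps. Longest linear sequence: 9 steps (steps 1–5, then 7–10); the ring A branch is step 6.

**Steps most likely to fail**

Step 9. The acyl anion equivalent may form slowly at an electron-rich aldehyde flanked by two ortho oxygens. The amine may instead trigger aldol condensation of the aryloxymethyl ketone onto the aldehyde, ending in a benzofuran. Enantioface selection at the twisted ortho-methoxyaryl ketone may be poor. The fallback takes stereocontrol out of the ring closure. It sets out from 15: the small achiral carbene from 2-(pentafluorophenyl)-6,7-dihydro-5H-pyrrolo[2,1-c][1,2,4]triazol-2-ium tetrafluoroborate (Et3N, toluene, rt) should close ring C to the racemic bis-silyl ketol F1. Preparative chromatography on a chiral stationary phase (amylose tris(3,5-dimethylphenylcarbamate)) should then separate 16 from its (3R) antipode F2, and the route resumes at 16.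

Step 2. The base may deprotonate next to bromine, leading to aryne formation or halogen migration. The carbamoyl group may shift to carbon on warming. The bromide may be attacked at its tertiary terminus. The fallback uses no directed metalation. It sets out from 1: NaH in toluene gives sodium 4-bromo-3-methoxyphenolate F3, whose tight ion pair in the non-polar medium should be C-alkylated ortho to oxygen by prenyl bromide 3. The 2-prenyl phenol 6 is separated from its regioisomers by chromatography, and the route resumes at 6 with steps 1 and 3 left out.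

Step 7. Both phenols may be alkylated, and carbonate may induce aldol condensation of the product onto its own aldehyde. The fallback makes the ether bond under neutral redox-condensation conditions. It sets out from 11: HCO2Na in aqueous EtOH at reflux should displace chloride to give 2-{2-methoxy-3-(3-methylbut-2-en-1-yl)-4-[tri(propan-2-yl)silyloxy]phenyl}-2-oxoethyl formate F4. This solvolyses in the same pot to 2-hydroxy-1-{2-methoxy-3-(3-methylbut-2-en-1-yl)-4-[tri(propan-2-yl)silyloxy]phenyl}ethan-1-one F5. Mitsunobu coupling of this hydroxy ketone with 13 (PPh3, diisopropyl azodicarboxylate, THF, 0 °C → rt) should engage one of the two equivalent acidic phenols and return to the route at 14.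

**Further compounds**

F1 | step 9 | racemic 5-[tert-butyl(dimethyl)silyloxy]-3-hydroxy-7-methoxy-3-{2-methoxy-3-(3-methylbut-2-en-1-yl)-4-[tri(propan-2-yl)silyloxy]phenyl}-2,3-dihydro-4H-chromen-4-one | COc1cc(O[Si](C)(C)C(C)(C)C)c2c(c1)OCC(O)(c1ccc(O[Si](C(C)C)(C(C)C)C(C)C)c(CC=C(C)C)c1OC)C2=O
F2 | step 9 | (3R)-5-[tert-butyl(dimethyl)silyloxy]-3-hydroxy-7-methoxy-3-{2-methoxy-3-(3-methylbut-2-en-1-yl)-4-[tri(propan-2-yl)silyloxy]phenyl}-2,3-dihydro-4H-chromen-4-one | COc1cc(O[Si](C)(C)C(C)(C)C)c2c(c1)OC[C@](O)(c1ccc(O[Si](C(C)C)(C(C)C)C(C)C)c(CC=C(C)C)c1OC)C2=O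
F3 | step 2 | sodium 4-bromo-3-methoxyphenolate | COc1cc([O-])ccc1Br.[Na+]
F4 | step 7 | 2-{2-methoxy-3-(3-methylbut-2-en-1-yl)-4-[tri(propan-2-yl)silyloxy]phenyl}-2-oxoethyl formate | O=COCC(=O)c1ccc(O[Si](C(C)C)(C(C)C)C(C)C)c(CC=C(C)C)c1OC
F5 | step 7 | 2-hydroxy-1-{2-methoxy-3-(3-methylbut-2-en-1-yl)-4-[tri(propan-2-yl)silyloxy]phenyl}ethan-1-one | OCC(=O)c1ccc(O[Si](C(C)C)(C(C)C)C(C)C)c(CC=C(C)C)c1OC
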